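The central tetrahydrofuran ring (O1, C2–C5) bears a 4-hydroxyphenyl group on each oxygen-bound carbon, and its C3–C4 bond joins two identical (2S,3S)-dihydrobenzofuran halves: the core is a masked dimer of one 4-hydroxystilbene. Everything rests on cutting C3–C4 and both ring C–O bonds. Anodic oxidation of one enantiopure stilbene phenol (other phenols benzylated, ortho positions blocked by chlorine) joins two styryl β-carbons to a bis(quinone methide); water adds to one methide carbon and the resulting hydroxyl closes the ring onto the other (O1–C5). One operation forms three bonds and four stereocentres. The monomer arises from an enantioselective rhodium-carbene C–H insertion and a Heck reaction.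

Key step: step 11

Assumption: in step 7 Rh2(S-PTAD)4 (dirhodium tetrakis[(S)-(1-adamantyl)(phthalimido)acetate]) is taken to deliver the 3S product; if the sense of induction is the opposite, Rh2(R-PTAD)4 is used and nothing else changes.

Remark on numbering: in the tetrahydrofuran, C2 is the oxygen-bound carbon whose aryl group is cis to the benzofuranyl group on C3, and C5 is the one whose aryl group is trans to the benzofuranyl group on C4; in this numbering the ring is 2S,3S,4S,5R.

Abbreviation: BF = (2S,3S)-6-(benzyloxy)-2-[4-(benzyloxy)phenyl]-3-[3,5-bis(benzyloxy)phenyl]-2,3-dihydro-1-benzofuran-4-yl.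

Step 1
Reactants: 1 5-bromobenzene-1,3-diol
Product: 2 2-bromo-4,6-dihydroxybenzaldehyde
Conditions: POCl3, DMF, MeCN, 0 °C → rt; then H2O, 50 °C
Reagents that add atoms: DMF, CN(C)C=O (formyl carbon); water, O (carbonyl oxygen)
Why: Vilsmeier–Haack formylation of the electron-rich resorcinol should take place at C4, ortho to one hydroxyl and para to the other as in other 5-substituted resorcinols, which puts the formyl group between a hydroxyl and the bromine.

Step 2
Reactants: 2 2-bromo-4,6-dihydroxybenzaldehyde
Product: 3 4-(benzyloxy)-2-bromo-6-hydroxybenzaldehyde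
Conditions: BnBr (1.05 equiv), NaHCO3, MeCN, 80 °C
Reagents that add atoms: benzyl bromide, BrCc1ccccc1
Why: Williamson etherification with a weak base should benzylate only the para hydroxyl, because the ortho hydroxyl is held in a hydrogen bond to the formyl group and is less acidic.

Step 3
Reactants: 3 4-(benzyloxy)-2-bromo-6-hydroxybenzaldehyde; 4 1-(benzyloxy)-4-(chloromethyl)benzene
Product: 5 4-(benzyloxy)-2-{[4-(benzyloxy)benzyl]oxy}-6-bromobenzaldehyde
Conditions: K2CO3, KI (cat.), DMF, 60 °C
Reagents that add atoms: none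
Why: Williamson etherification of the remaining chelated phenol under stronger conditions installs the 4-(benzyloxy)benzyl ether whose benzylic CH2 group is the later site of C–H insertion.

Step 4
Reactants: 5 4-(benzyloxy)-2-{[4-(benzyloxy)benzyl]oxy}-6-bromobenzaldehyde; 6 1,3-bis(benzyloxy)-5-bromobenzene
Product: 8 racemic [4-(benzyloxy)-2-{[4-(benzyloxy)benzyl]oxy}-6-bromophenyl][3,5-bis(benzyloxy)phenyl]methanol, via aryl Grignard reagent 7 (not isolated)
Conditions: 6, Mg, THF, 50 °C; then 5, THF, 0 °C; aq NH4Cl
Reagents that add atoms: none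
Why: Grignard addition of the preformed aryl magnesium bromide to the aldehyde is much faster than halogen–metal exchange at the aryl bromide and gives the racemic diarylmethanol, whose stereocentre is erased in the next step.

Step 5
Reactants: 8 racemic diarylmethanol
Product: 9 [4-(benzyloxy)-2-{[4-(benzyloxy)benzyl]oxy}-6-bromophenyl][3,5-bis(benzyloxy)phenyl]methanone
Conditions: Dess–Martin periodinane, CH2Cl2, rt
Reagents that add atoms: none
Why: Dess–Martin oxidation turns the doubly benzylic secondary alcohol into the diaryl ketone under neutral conditions that leave the benzyl ethers and the aryl bromide untouched.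

Step 6
Reactants: 9 diaryl ketone
Product: 10 hydrazone of ketone 9 (free NH2)
Conditions: N2H4·H2O (excess), AcOH (cat.), n-BuOH, 110 °C
Reagents that add atoms: hydrazine, NN
Why: Hydrazone formation by acid-catalysed condensation of the ketone with a large excess of hydrazine, heat making up for the two ortho substituents while the unactivated aryl bromide is not displaced.

Step 7
Reactants: 10 hydrazone
Product: 12 (2R,3S)-6-(benzyloxy)-2-[4-(benzyloxy)phenyl]-3-[3,5-bis(benzyloxy)phenyl]-4-bromo-2,3-dihydro-1-benzofuran (2,3-cis), via diaryldiazomethane 11 (not isolated)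
Conditions: MnO2, CH2Cl2, 0 °C; filter; then Rh2(S-PTAD)4 (1 mol %), CH2Cl2, −20 °C → rt
Reagents that add atoms: none
Why: MnO2 dehydrogenates the hydrazone to diaryldiazomethane 11, and its donor/donor rhodium carbene undergoes an enantioselective intramolecular C–H insertion into the benzylic C–H bond alpha to the ether oxygen through a five-membered transition state, the chiral carboxylate ligands fixing C3 as S and the concerted insertion giving the 2,3-cis ring.

Step 8
Reactants: 12 cis-dihydrobenzofuran
Product: 13 (2S,3S)-6-(benzyloxy)-2-[4-(benzyloxy)phenyl]-3-[3,5-bis(benzyloxy)phenyl]-4-bromo-2,3-dihydro-1-benzofuran (2,3-trans)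
Conditions: TFA, CH2Cl2, 0 °C
Reagents that add atoms: none
Why: Acid-mediated epimerisation under thermodynamic control: reversible ionisation of the C2–O bond to the 4-(benzyloxy)benzylic cation and reclosure by the phenol oxygen turns the C2 aryl group trans to the C3 aryl group, while C3, which cannot ionise, keeps the S configuration set in step 7.

Step 9
Reactants: 14 3,5-dichloro-4-hydroxybenzaldehyde
Product: 15 2,6-dichloro-4-ethenylphenol
Conditions: Ph3PCH3Br, KOt-Bu (2.5 equiv each), THF, 0 °C → rt
Reagents that add atoms: methyltriphenylphosphonium bromide, C[P+](c1ccccc1)(c1ccccc1)c1ccccc1.[Br-]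
Why: Wittig methylenation with excess ylide, one equivalent of base being spent on the acidic phenol, converts the aldehyde into the styrene.

Step 10
Reactants: 13 trans-4-bromodihydrobenzofuran; 15 2,6-dichloro-4-ethenylphenol
Product: 16 4-[(E)-2-(BF)ethenyl]-2,6-dichlorophenol
Conditions: Pd(OAc)2, P(o-tol)3, NaOAc, DMF, 120 °C
Reagents that add atoms: none
Why: Mizoroki–Heck reaction in which zerovalent palladium inserts into the C–Br bond but not into the stronger C–Cl bonds of the electron-rich phenol, and syn insertion followed by syn β-hydride elimination gives the E-stilbene without touching the stereocentres.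

Step 11
Reactants: 16 4-[(E)-2-(BF)ethenyl]-2,6-dichlorophenol (two molecules)
Product: 19 4,4′-[(2S,3S,4S,5R)-3,4-bis(BF)oxolane-2,5-diyl]bis(2,6-dichlorophenol), via bis(quinone methide) 17 (not isolated), via hydroxy quinone methide 18 (not isolated)
Conditions: graphite anode, Pt cathode, divided cell, anode held just above the onset of the phenol wave (about +0.3 V vs Ag/AgCl), 1 F/mol, 2,6-lutidine, LiClO4, MeCN/THF/H2O, 0 °C → rt
Reagents that add atoms: water, O
Why: Anodic one-electron oxidation of the lutidine-bound phenol of 16 gives a phenoxyl radical whose ortho carbons are blocked by chlorine, so two radicals combine at their styryl β-carbons (the C3–C4 bond) to the bis(quinone methide) 17; water then adds in a 1,6-sense to one methide carbon (C2) to give 18, and its new benzylic hydroxyl closes the tetrahydrofuran by a 5-exo-trig oxa-1,6-addition to the other methide carbon, which forms the O1–C5 bond and restores the second chlorophenol. The closest known reaction type is the oxidative β,β-dehydrodimerisation of 4-hydroxystilbenes and 4-propenylphenols with capture of water, which gives 2,5-diaryltetrahydrofurans under chemical, enzymatic and anodic oxidation. C3 and C4 are set in the radical combination by the two resident (2S,3S)-dihydrobenzofurans, whose 3-aryl groups each screen one face of the adjacent β-carbon (identical, hence matched, partners); because this central bond is weak and can reopen, the C2-symmetric 3,4-threo isomer should be funnelled into product by the irreversible hydration. C2 is set by attack of water on the methide face anti to the bulky C3–C4 branch in the conformer that minimises allylic strain, which gives the 2,3-cis relation, and C5 is set in the ring closure, whose envelope transition state places the incoming aryl group trans to the benzofuranyl group on C4. The step needs oxidation of the only free phenol among four oxygenated arenes and β,β rather than β,ortho or β,O coupling: the chlorine atoms make this phenol the most acidic and most easily oxidised site and block its ortho carbons, the benzyl ethers silence all other phenols, and the potential is held below the wave of the non-conjugated chlorophenols of the product.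

Step 12
Reactants: 19 octabenzyl tetrachloro tetramer
Product: 20 4,4′-[(2S,3S,4S,5R)-3,4-bis{(2S,3S)-3-(3,5-dihydroxyphenyl)-6-hydroxy-2-(4-hydroxyphenyl)-2,3-dihydro-1-benzofuran-4-yl}oxolane-2,5-diyl]diphenol (target)
Conditions: H2 (1 atm), Pd/C, NaOAc, THF/MeOH, rt
Reagents that add atoms: none
Why: Catalytic hydrogenolysis should cleave the eight aryl benzyl ethers and, with NaOAc taking up the HCl, the four aryl C–Cl bonds (hydrodechlorination), while the buffered neutral medium should spare the cyclic benzylic C–O bonds and prevent acid-induced epimerisation at C2 of the tetrahydrofuran.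

Compound list

1 | 5-bromobenzene-1,3-diol (5-bromoresorcinol) | Oc1cc(O)cc(Br)c1 | starting material
2 | 2-bromo-4,6-dihydroxybenzaldehyde | O=Cc1c(O)cc(O)cc1Br | intermediate
3 | 4-(benzyloxy)-2-bromo-6-hydroxybenzaldehyde | O=Cc1c(O)cc(OCc2ccccc2)cc1Br | intermediate
4 | 1-(benzyloxy)-4-(chloromethyl)benzene (4-(benzyloxy)benzyl chloride) | ClCc1ccc(OCc2ccccc2)cc1 | starting material
5 | 4-(benzyloxy)-2-{[4-(benzyloxy)benzyl]oxy}-6-bromobenzaldehyde | O=Cc1c(OCc2ccc(OCc3ccccc3)cc2)cc(OCc2ccccc2)cc1Br | intermediate
6 | 1,3-bis(benzyloxy)-5-bromobenzene | Brc1cc(OCc2ccccc2)cc(OCc2ccccc2)c1 | starting material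
7 | [3,5-bis(benzyloxy)phenyl]magnesium bromide (formed in the flask) | Br[Mg]c1cc(OCc2ccccc2)cc(OCc2ccccc2)c1 | intermediate
8 | racemic [4-(benzyloxy)-2-{[4-(benzyloxy)benzyl]oxy}-6-bromophenyl][3,5-bis(benzyloxy)phenyl]methanol | OC(c1cc(OCc2ccccc2)cc(OCc2ccccc2)c1)c1c(OCc2ccc(OCc3ccccc3)cc2)cc(OCc2ccccc2)cc1Br | intermediate
9 | [4-(benzyloxy)-2-{[4-(benzyloxy)benzyl]oxy}-6-bromophenyl][3,5-bis(benzyloxy)phenyl]methanone | O=C(c1cc(OCc2ccccc2)cc(OCc2ccccc2)c1)c1c(OCc2ccc(OCc3ccccc3)cc2)cc(OCc2ccccc2)cc1Br | intermediate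
10 | hydrazone of ketone 9 (C=N–NH2) | NN=C(c1cc(OCc2ccccc2)cc(OCc2ccccc2)c1)c1c(OCc2ccc(OCc3ccccc3)cc2)cc(OCc2ccccc2)cc1Br | intermediate
11 | diaryldiazomethane from 10 (formed in the flask) | [N-]=[N+]=C(c1cc(OCc2ccccc2)cc(OCc2ccccc2)c1)c1c(OCc2ccc(OCc3ccccc3)cc2)cc(OCc2ccccc2)cc1Br | intermediate
12 | (2R,3S)-6-(benzyloxy)-2-[4-(benzyloxy)phenyl]-3-[3,5-bis(benzyloxy)phenyl]-4-bromo-2,3-dihydro-1-benzofuran (2,3-cis) | C(Oc1ccc([C@@H]2Oc3cc(OCc4ccccc4)cc(Br)c3[C@@H]2c2cc(OCc3ccccc3)cc(OCc3ccccc3)c2)cc1)c1ccccc1 | intermediate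
13 | (2S,3S)-6-(benzyloxy)-2-[4-(benzyloxy)phenyl]-3-[3,5-bis(benzyloxy)phenyl]-4-bromo-2,3-dihydro-1-benzofuran (2,3-trans) | C(Oc1ccc([C@H]2Oc3cc(OCc4ccccc4)cc(Br)c3[C@@H]2c2cc(OCc3ccccc3)cc(OCc3ccccc3)c2)cc1)c1ccccc1 | intermediate
14 | 3,5-dichloro-4-hydroxybenzaldehyde | O=Cc1cc(Cl)c(O)c(Cl)c1 | starting material
15 | 2,6-dichloro-4-ethenylphenol | C=Cc1cc(Cl)c(O)c(Cl)c1 | intermediate
16 | 4-[(E)-2-(BF)ethenyl]-2,6-dichlorophenol (protected, chlorine-blocked stilbene monomer) | C(Oc1ccc([C@H]2Oc3cc(OCc4ccccc4)cc(/C=C/c4cc(Cl)c(O)c(Cl)c4)c3[C@@H]2c2cc(OCc3ccccc3)cc(OCc3ccccc3)c2)cc1)c1ccccc1 | intermediate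
17 | 4,4′-[(2S,3S)-2,3-bis(BF)butane-1,4-diylidene]bis(2,6-dichlorocyclohexa-2,5-dien-1-one) (bis(quinone methide), formed in the flask) | C(Oc1ccc([C@H]2Oc3cc(OCc4ccccc4)cc([C@@H](C=C4C=C(Cl)C(=O)C(Cl)=C4)[C@@H](c4cc(OCc5ccccc5)cc5c4[C@H](c4cc(OCc6ccccc6)cc(OCc6ccccc6)c4)[C@@H](c4ccc(OCc6ccccc6)cc4)O5)C=C4C=C(Cl)C(=O)C(Cl)=C4)c3[C@@H]2c2cc(OCc3ccccc3)cc(OCc3ccccc3)c2)cc1)c1ccccc1 | intermediate
18 | 2,6-dichloro-4-[(1S,2S,3S)-2,3-bis(BF)-4-(3,5-dichloro-4-oxocyclohexa-2,5-dien-1-ylidene)-1-hydroxybutyl]phenol (hydroxy quinone methide, formed in the flask) | C(Oc1ccc([C@H]2Oc3cc(OCc4ccccc4)cc([C@@H]([C@H](O)c4cc(Cl)c(O)c(Cl)c4)[C@@H](c4cc(OCc5ccccc5)cc5c4[C@H](c4cc(OCc6ccccc6)cc(OCc6ccccc6)c4)[C@@H](c4ccc(OCc6ccccc6)cc4)O5)C=C4C=C(Cl)C(=O)C(Cl)=C4)c3[C@@H]2c2cc(OCc3ccccc3)cc(OCc3ccccc3)c2)cc1)c1ccccc1 | intermediate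
19 | 4,4′-[(2S,3S,4S,5R)-3,4-bis(BF)oxolane-2,5-diyl]bis(2,6-dichlorophenol) | C(Oc1ccc([C@H]2Oc3cc(OCc4ccccc4)cc([C@@H]4[C@@H](c5cc(OCc6ccccc6)cc6c5[C@H](c5cc(OCc7ccccc7)cc(OCc7ccccc7)c5)[C@@H](c5ccc(OCc7ccccc7)cc5)O6)[C@H](c5cc(Cl)c(O)c(Cl)c5)O[C@@H]4c4cc(Cl)c(O)c(Cl)c4)c3[C@@H]2c2cc(OCc3ccccc3)cc(OCc3ccccc3)c2)cc1)c1ccccc1 | intermediate
20 | 4,4′-[(2S,3S,4S,5R)-3,4-bis{(2S,3S)-3-(3,5-dihydroxyphenyl)-6-hydroxy-2-(4-hydroxyphenyl)-2,3-dihydro-1-benzofuran-4-yl}oxolane-2,5-diyl]diphenol (CNP0270490.1) | Oc1ccc([C@H]2Oc3cc(O)cc([C@@H]4[C@@H](c5cc(O)cc6c5[C@H](c5cc(O)cc(O)c5)[C@@H](c5ccc(O)cc5)O6)[C@H](c5ccc(O)cc5)O[C@@H]4c4ccc(O)cc4)c3[C@@H]2c2cc(O)cc(O)c2)cc1 | target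

Total step count: 12.
Longest linear sequence: 11 steps (steps 1 to 8, then 10, 11 and 12); step 9 is a one-step side branch.

Steps most likely to fail

Step 11 (key step). The radical combination may not select the C2-symmetric 3,4-threo mode among the three possible diastereomers. Water may add to the wrong methide face, giving 2,3-trans instead of 2,3-cis. The product phenols may also be oxidised further when conversion is pushed. The fallback splits the cascade into a chemical two-stage sequence that sets out from 16 and comes back at 19. Stoichiometric Ag2O in dry CH2Cl2 over molecular sieves at 0 °C should convert 16 into the bis(quinone methide) 17. It is held in solution without a nucleophile, so that its diastereomers can equilibrate through reversible homolysis of the central C–C bond. The solution is then added at −20 °C to THF/water buffered with NaHCO3, so that hydration and 5-exo ring closure to 19 take place as a separate, kinetically controlled event. This fallback makes no compound outside the compound list (F0).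

Step 7. The doubly ortho-substituted diaryldiazomethane may form azine or carbene dimer instead of inserting, or the twisted carbene may be discriminated poorly by the chiral dirhodium catalyst, which would leave C3 in low enantiomeric purity. The fallback sets out from ketone 9 and comes back at 13 without any carbene. The phosphazene base P4-t-Bu in toluene should deprotonate the benzylic ether CH2 group, and the carbanion adds to the ketone. Dehydration with TsOH should then give the flat 6-(benzyloxy)-2-[4-(benzyloxy)phenyl]-3-[3,5-bis(benzyloxy)phenyl]-4-bromo-1-benzofuran F1. Ionic hydrogenation (Et3SiH, TFA, CH2Cl2, 0 °C) should reduce the furan C2=C3 bond to the racemic trans-2,3-dihydrobenzofuran, that is 13 together with its (2R,3R)-enantiomer F2. Preparative chromatography on a chiral stationary phase then delivers 13.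

Step 12. Hydrogenolytic opening of the cyclic benzylic C–O bonds (tetrahydrofuran and dihydrobenzofurans) may compete with the slow loss of the four aryl chlorides, or dechlorination may stay incomplete. The fallback sets out from 19 and comes back at 20 in two stages. Non-reductive debenzylation with BCl3 and pentamethylbenzene in CH2Cl2 at −78 °C should give 4,4′-[(2S,3S,4S,5R)-3,4-bis{(2S,3S)-3-(3,5-dihydroxyphenyl)-6-hydroxy-2-(4-hydroxyphenyl)-2,3-dihydro-1-benzofuran-4-yl}oxolane-2,5-diyl]bis(2,6-dichlorophenol) F3. The chlorine atoms make the two benzylic carbons of the tetrahydrofuran poor cation precursors at this stage, so C2 should keep its configuration. A short hydrodechlorination on this benzyl-free substrate (H2, Pd/C, NaOAc, MeOH, rt) should then give 20.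

Further compounds

F0 | step 11 | none | none
F1 | step 7 | 6-(benzyloxy)-2-[4-(benzyloxy)phenyl]-3-[3,5-bis(benzyloxy)phenyl]-4-bromo-1-benzofuran | Brc1cc(OCc2ccccc2)cc2oc(-c3ccc(OCc4ccccc4)cc3)c(-c3cc(OCc4ccccc4)cc(OCc4ccccc4)c3)c12
F2 | step 7 | (2R,3R)-6-(benzyloxy)-2-[4-(benzyloxy)phenyl]-3-[3,5-bis(benzyloxy)phenyl]-4-bromo-2,3-dihydro-1-benzofuran (enantiomer of 13) | C(Oc1ccc([C@@H]2Oc3cc(OCc4ccccc4)cc(Br)c3[C@H]2c2cc(OCc3ccccc3)cc(OCc3ccccc3)c2)cc1)c1ccccc1
F3 | step 12 | 4,4′-[(2S,3S,4S,5R)-3,4-bis{(2S,3S)-3-(3,5-dihydroxyphenyl)-6-hydroxy-2-(4-hydroxyphenyl)-2,3-dihydro-1-benzofuran-4-yl}oxolane-2,5-diyl]bis(2,6-dichlorophenol) | Oc1ccc([C@H]2Oc3cc(O)cc([C@@H]4[C@@H](c5cc(O)cc6c5[C@H](c5cc(O)cc(O)c5)[C@@H](c5ccc(O)cc5)O6)[C@H](c5cc(Cl)c(O)c(Cl)c5)O[C@@H]4c4cc(Cl)c(O)c(Cl)c4)c3[C@@H]2c2cc(O)cc(O)c2)cc1
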